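**Plan**
Retrosynthesis: the two acetates come off first. Then C11=C12 is cut (Julia–Kocienski: decalin C11 sulfone plus C12–C16 aldehyde), then C17–O (allylic oxidation), C9–C11 (methyl addition to a C9 ketone), and last C1–C10 and C4–C5 (Diels–Alder).
Enabling feature: ring B (C5–C10) carries O on C6, the C7=C8 alkene with the one-carbon branch C17 on C8, a carbon-bearing C9 and a methylated quaternary C10. This is 2,6-dimethyl-1,4-benzoquinone with one ring C=C as C10=C5, so ring B is bought and ring A is annulated onto it.
Forward: ring A closes in step 1. Ring B is then edited in the order C6 mask, C2=C3 saturation, C11 onto C9, C5 inversion, C6 reduction, C9=C11, C11–O, C11–S, C17–O. The side chain is joined in step 18.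
Stereochemistry: C10 comes from the chiral oxazaborolidinium cation. C5 is set by equilibrating the 7-en-6-one, postponed on purpose until C9 is tetrahedral. C6 (hydride) and C9 (hydroboration) are set by attack anti to the axial C10 methyl, C13 comes from (R)-2-methylglycidol, and the E alkene comes from the olefination.

Key step: step 1

Assumption: the facial sense of the catalyst is extrapolated from the α-C–H···O binding model for quinones, which predicts that the (S)-diphenylprolinol-derived cation gives the C10 configuration of the target. If the sense is the reverse, the equally available (R)-catalyst is used and nothing else changes.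
Numbering: labdane numbering throughout (ring A C1–C5/C10, ring B C5–C10, C17 on C8, C18/C19 on C4, C20 = methyl on C10, side chain C11–C16).

Step 1
Reactants: 1 2,6-dimethyl-1,4-benzoquinone; 2 4-methylpenta-1,3-diene
Product: 3 cis-fused ene-dione adduct (5S,10R)
Conditions: (S)-3,3-diphenyl-1-(o-tolyl)tetrahydropyrrolo[1,2-c][1,3,2]oxazaborole (20 mol%), Tf2NH (18 mol%), 2 (5 equiv), CH2Cl2, −78 → −20 °C
Reagents that add atoms: none
Why: The cationic boron binds the quinone carbonyl that becomes C6, the only one flanked by C–H groups and the more basic one because both β-carbons carry methyl donors, through the lone pair syn to an α-C–H that hydrogen-bonds to the catalyst oxygen, and this activates that C=C for a concerted but strongly asynchronous [4+2] cycloaddition. The closest known reaction type is the oxazaborolidinium-catalysed Diels–Alder reaction of dialkyl-1,4-benzoquinones with acyclic dienes, and the orientation is the one long known for this quinone with piperylene under BF3. Ring A closes as a six-membered carbocycle by intermolecular [4π+2π] annulation, with C1–C10 forming ahead of C4–C5. C10 is set by the catalyst, whose phenyl group covers one face of the bound C=C, and C5 follows from suprafacial addition, so the adduct is cis-fused. The regioselectivity that is needed is matched, because the unsubstituted and most nucleophilic diene terminus attacks the β-carbon C10 while the gem-dimethyl terminus, which carries the developing positive charge, closes on the hydrogen-bearing α-carbon C5; site selectivity is no issue since the two quinone C=C bonds are equivalent and the adduct is a much poorer dienophile than 1. The early C1–C10 bond relaxes the demand for a planar s-cis diene, which is what should make the cis methyl of 2 tolerable, and excess diene and the higher end temperature compensate for its low reactivity.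

Step 2
Reactants: 3 cis-fused ene-dione adduct
Product: 4 cis-fused 6-hydroxy-2,7-dien-9-one (5S,6R,10R)
Conditions: NaBH4 (0.5 equiv), CeCl3·7H2O, MeOH/CH2Cl2, −78 °C
Reagents that add atoms: none
Why: Luche 1,2-reduction should take the C6 carbonyl, flanked by a CH and a vinylic CH, in preference to C9, wedged between quaternary C10 and the methyl-bearing C8; hydride is expected from the convex face (that of H-5 and C20), but this carbinol only masks C6 and its configuration is erased in step 5.

Step 3
Reactants: 4 cis-fused 6-hydroxy-2,7-dien-9-one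
Product: 5 cis-fused 6-hydroxy-7-en-9-one with saturated ring A (5S,6R,10R)
Conditions: H2 (1 atm), RhCl(PPh3)3 (5 mol%), benzene/EtOH, rt
Reagents that add atoms: none
Why: Homogeneous hydrogenation with RhCl(PPh3)3 is governed by alkene substitution, so the cis-disubstituted C2=C3 bond is saturated while the trisubstituted α-methyl enone survives, the selectivity familiar from carvone; no stereocentre is formed.

Step 4
Reactants: 5 cis-fused 6-hydroxy-7-en-9-one
Product: 6 cis-fused 9-methyl-7-ene-6,9-diol (5S,6R,9S,10R)
Conditions: MeLi (3 equiv), Et2O/THF, −78 → 0 °C; then H2O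
Reagents that add atoms: methyllithium, [Li]C
Why: This is the 1,2-addition of a small, hard organolithium to a non-enolisable enone: the first equivalent only makes the inert C6 alkoxide, and the next brings in C11 and makes C9 tetrahedral; attack is expected from the convex face, and the new centre has no lasting consequence because C9 becomes sp2 again in step 8.

Step 5
Reactants: 6 cis-fused 9-methyl-7-ene-6,9-diol
Product: 8 trans-fused 9-hydroxy-9-methyl-7-en-6-one (5R,9S,10R), via cis-fused hydroxy enone 7 (not isolated)
Conditions: (n-Pr4N)RuO4 (5 mol%), NMO, 4 Å sieves, CH2Cl2, rt; filtration through SiO2, concentration; NaOMe (0.5 equiv), MeOH, rt → 40 °C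
Reagents that add atoms: none
Why: Ley–Griffith oxidation touches only the secondary allylic alcohol, and base epimerisation through the C5 enolate then sets H-5 anti to C20, because with C9 tetrahedral and fully substituted each cis-decalin conformer puts either C9 syn-axial to the axial C4 methyl or C6 axial on ring A, so the trans fusion (the one that 7-en-6-one labdanes keep under methoxide) should be the thermodynamic product, which could not be assumed for the flat ene-dione 3, where a cis conformer relieves the C4/C10 methyl clash at little cost.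

Step 6
Reactants: 8 trans-fused 9-hydroxy-9-methyl-7-en-6-one
Product: 9 trans-fused 9-methyl-7-ene-6,9-diol (5R,6S,9S,10R), 6-OH syn to C20
Conditions: NaBH4, CeCl3·7H2O, MeOH, −78 °C
Reagents that add atoms: none
Why: In this Luche 1,2-reduction the face of the C6 carbonyl syn to C20 is closed by the axial methyls on C10 and C4, so hydride arrives anti to them and gives the axial (6S) alcohol.

Step 7
Reactants: 9 trans-fused 9-methyl-7-ene-6,9-diol
Product: 10 6-O-TBS ether with free tertiary 9-OH (5R,6S,9S,10R)
Conditions: TBSOTf (1.1 equiv), 2,6-lutidine, CH2Cl2, −78 → 0 °C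
Reagents that add atoms: tert-butyldimethylsilyl triflate, CC(C)(C)[Si](C)(C)OS(=O)(=O)C(F)(F)F
Why: The silyl triflate is reactive enough for the hindered axial secondary alcohol, and with one equivalent at low temperature the still more hindered tertiary carbinol should stay free.

Step 8
Reactants: 10 6-O-TBS ether with free tertiary 9-OH
Product: 11 trans-fused 6-silyloxy-7,9(11)-diene (5R,6S,10R)
Conditions: Burgess reagent (MeO2CN−SO2N+Et3, 2 equiv), toluene, 60 °C
Reagents that add atoms: none
Why: In this Burgess dehydration (syn elimination of a tertiary sulfamate) C10 is quaternary and C8 is sp2, so the C11 methyl is the only source of a β-hydrogen and the exocyclic C9=C11 bond, conjugated with C7=C8, is the only alkene that can form by 1,2-elimination.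

Step 9
Reactants: 11 trans-fused 6-silyloxy-7,9(11)-diene
Product: 13 11-hydroxy-6-silyloxy-7-ene (5R,6S,9R,10S), H-9 anti to C20, via B-alkyl-9-BBN adduct 12 (not isolated)
Conditions: 9-BBN dimer, THF, rt → 55 °C; then 3 M NaOH, 30% H2O2, 0 °C → rt
Reagents that add atoms: 9-borabicyclo[3.3.1]nonane, B1C2CCCC1CCC2 (in 12 only); hydrogen peroxide, OO
Why: In this hydroboration–oxidation the bulky borane adds only to the 1,1-disubstituted C9=C11 bond with boron on the CH2 terminus and delivers hydrogen to C9 on the face anti to the axial C20 and the 6-silyloxy group, which makes C11 equatorial as in the target, and the C–B bond is oxidised with retention.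

Step 10
Reactants: 13 11-hydroxy-6-silyloxy-7-ene
Product: 14 C11 1-phenyltetrazol-5-yl sulfide (5R,6S,9R,10R)
Conditions: 1-phenyl-1H-tetrazole-5-thiol, PPh3, DIAD, THF, 0 °C → rt
Reagents that add atoms: 1-phenyl-1H-tetrazole-5-thiol, Sc1nnnn1-c1ccccc1
Why: In this Mitsunobu thioetherification the acidic thiol displaces the activated primary C11–O bond in an SN2 step that touches no stereocentre, a displacement that β-branched primary alcohols of the drimenol type are known to undergo.

Step 11
Reactants: 14 C11 1-phenyltetrazol-5-yl sulfide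
Product: 15 C11 1-phenyltetrazol-5-yl sulfone (5R,6S,9R,10R)
Conditions: (NH4)6Mo7O24·4H2O (10 mol%), 30% H2O2, EtOH, 0 °C → rt
Reagents that add atoms: hydrogen peroxide, OO
Why: Molybdate-catalysed peroxide oxidation of a sulfide to the sulfone is much faster than epoxidation of the hindered C7=C8 bond, which the allylic silyloxy group deactivates further.

Step 12
Reactants: 15 C11 1-phenyltetrazol-5-yl sulfone
Product: 16 17-hydroxy sulfone (5R,6S,9S,10R)
Conditions: SeO2 (0.3 equiv), t-BuOOH (3 equiv), CH2Cl2, 0 °C → rt
Reagents that add atoms: selenium dioxide, O=[Se]=O (oxygen carrier); tert-butyl hydroperoxide, CC(C)(C)OO (terminal oxygen source)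
Why: In this Riley allylic oxidation (ene reaction, then [2,3]-shift) selenium binds the less substituted C7 and hydrogen is taken on the C8 side, where the C17 methyl should win over the hindered tertiary C9–H that the sulfonylmethyl group deactivates, the site selectivity known for drim-7-enes with an electron-poor C11 substituent.

Step 13
Reactants: 16 17-hydroxy sulfone
Product: 17 6,17-bis-O-TBS sulfone (5R,6S,9S,10R)
Conditions: TBSCl, imidazole, DMF, rt
Reagents that add atoms: tert-butyldimethylsilyl chloride, CC(C)(C)[Si](C)(C)Cl
Why: This is a standard silylation of an unhindered primary allylic alcohol, needed because the coupling uses a strong base.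

Step 14
Reactants: 18 (R)-2-methylglycidol
Product: 19 (S)-triethyl[(2-methyloxiran-2-yl)methoxy]silane
Conditions: Et3SiCl, imidazole, CH2Cl2, 0 °C
Reagents that add atoms: chlorotriethylsilane, CC[Si](Cl)(CC)CC
Why: This is a standard silylation of the primary alcohol; the quaternary epoxide carbon is the future C13 and is bought in enantiopure form (the descriptor changes only through the priority rules).

Step 15
Reactants: 19 (S)-triethyl[(2-methyloxiran-2-yl)methoxy]silane
Product: 20 (S)-2-methyl-1-(triethylsilyloxy)but-3-en-2-ol
Conditions: Me3S+ I− (3 equiv), n-BuLi (2.9 equiv), THF, −10 °C → rt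
Reagents that add atoms: trimethylsulfonium iodide, C[S+](C)C.[I-]
Why: In this one-carbon homologation of a terminal epoxide to an allylic alcohol, dimethylsulfonium methylide opens the epoxide at its CH2 terminus (future C14) and loss of Me2S from the betaine makes the C14=C15 vinyl group; no bond to the stereocentre is broken, and a silyl shift between the two oxygens would be harmless because step 16 silylates both.

Step 16
Reactants: 20 (S)-2-methyl-1-(triethylsilyloxy)but-3-en-2-ol
Product: 21 (S)-2-methylbut-3-ene-1,2-diol bis(triethylsilyl) ether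
Conditions: Et3SiOTf, 2,6-lutidine, CH2Cl2, −78 → 0 °C
Reagents that add atoms: triethylsilyl triflate, CC[Si](CC)(CC)OS(=O)(=O)C(F)(F)F
Why: Silyl triflate with lutidine is the standard way to silylate a tertiary alcohol and is too mild to ionise the allylic carbinol.

Step 17
Reactants: 21 (S)-2-methylbut-3-ene-1,2-diol bis(triethylsilyl) ether
Product: 22 (S)-2-methyl-2-(triethylsilyloxy)but-3-enal
Conditions: (COCl)2, DMSO, CH2Cl2, −78 → −35 °C; Et3N, → 0 °C
Reagents that add atoms: none
Why: This is a Swern oxidation applied directly to a primary triethylsilyl ether: the chlorosulfonium salt exchanges only the unhindered primary silyl group for an alkoxysulfonium ion, the tertiary silyl ether stays, and the aldehyde has no α-hydrogen, so C13 cannot epimerise.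

Step 18
Reactants: 17 6,17-bis-O-TBS sulfone; 22 (S)-2-methyl-2-(triethylsilyloxy)but-3-enal
Product: 23 fully silylated (11E)-labda-7,11,14-triene (5R,6S,9S,10S,13S)
Conditions: KN(SiMe3)2 added to 17 and 22 (1.5 equiv), DME, −60 °C → rt
Reagents that add atoms: none
Why: In this Julia–Kocienski olefination under Barbier conditions (possible because 22 cannot enolise), addition of the metallated sulfone, Smiles rearrangement and anti-periplanar loss of SO2 and tetrazolate form C11=C12, the potassium counter-ion, DME and two branched partners favour the anti adduct and hence the E alkene, and neither C9 nor C13 is deprotonated.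

Step 19
Reactants: 23 fully silylated (11E)-labda-7,11,14-triene
Product: 24 (11E)-labda-7,11,14-triene-6,13,17-triol (5R,6S,9S,10S,13S)
Conditions: n-Bu4NF (6 equiv), THF, rt → 45 °C
Reagents that add atoms: none
Why: Fluoride desilylation removes all three silyl groups under non-acidic conditions, so the tertiary doubly allylic C13 carbinol cannot ionise; warming is allowed for the hindered C6 ether.

Step 20
Reactants: 24 (11E)-labda-7,11,14-triene-6,13,17-triol
Product: 25 target, (5R,6S,9S,10S,13S,11E)-6,17-diacetoxylabda-7,11,14-trien-13-ol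
Conditions: Ac2O (4 equiv), pyridine, DMAP (10 mol%), CH2Cl2, 0 °C → rt
Reagents that add atoms: acetic anhydride, CC(=O)OC(C)=O
Why: DMAP-catalysed acetylation is chemoselective by steric class: the primary allylic and the secondary allylic alcohols are esterified, while a tertiary carbinol of the linalool type stays free at room temperature.

**Compound list**
1 | 2,6-dimethyl-1,4-benzoquinone | CC1=CC(=O)C=C(C)C1=O | starting material
2 | 4-methylpenta-1,3-diene | C=CC=C(C)C | starting material
3 | cis-fused ene-dione adduct, (4aS,8aR)-2,5,5,8a-tetramethyl-4a,5,8,8a-tetrahydronaphthalene-1,4-dione (C6 and C9 ketones, C7=C8 with C17, C2=C3, H-5 cis to C20) | O=C1C(C)=CC(=O)[C@H]2C(C)(C)C=CC[C@@]12C | intermediate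
4 | cis-fused 6-hydroxy-2,7-dien-9-one (5S,6R,10R), 6-OH anti to C20 | O=C1C(C)=C[C@@H](O)[C@H]2C(C)(C)C=CC[C@@]12C | intermediate
5 | cis-fused 6-hydroxy-7-en-9-one, ring A saturated (5S,6R,10R) | O=C1C(C)=C[C@@H](O)[C@H]2C(C)(C)CCC[C@@]12C | intermediate
6 | cis-fused 9-methyl-7-ene-6,9-diol (5S,6R,9S,10R), C11 syn to C20 | C[C@]1(O)C(C)=C[C@@H](O)[C@H]2C(C)(C)CCC[C@@]12C | intermediate
7 | cis-fused 9-hydroxy-9-methyl-7-en-6-one (5S,9S,10R), not isolated | C[C@]1(O)C(C)=CC(=O)[C@H]2C(C)(C)CCC[C@@]12C | intermediate
8 | trans-fused 9-hydroxy-9-methyl-7-en-6-one (5R,9S,10R), H-5 anti to C20 | C[C@]1(O)C(C)=CC(=O)[C@@H]2C(C)(C)CCC[C@@]12C | intermediate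
9 | trans-fused 9-methyl-7-ene-6,9-diol (5R,6S,9S,10R), 6-OH syn to C20 | C[C@]1(O)C(C)=C[C@H](O)[C@@H]2C(C)(C)CCC[C@@]12C | intermediate
10 | 6-O-TBS ether of 9, tertiary 9-OH free | C[C@]1(O)C(C)=C[C@H](O[Si](C)(C)C(C)(C)C)[C@@H]2C(C)(C)CCC[C@@]12C | intermediate
11 | trans-fused 6-(TBS-oxy)-7,9(11)-diene (5R,6S,10R) | C=C1C(C)=C[C@H](O[Si](C)(C)C(C)(C)C)[C@@H]2C(C)(C)CCC[C@@]12C | intermediate
12 | C11 B-alkyl-9-BBN adduct of 11, H-9 anti to C20, not isolated | C(B1C2CCCC1CCC2)[C@@H]3C(C)=C[C@H](O[Si](C)(C)C(C)(C)C)[C@@H]4C(C)(C)CCC[C@@]34C | intermediate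
13 | 11-hydroxy-6-(TBS-oxy)-7-ene (5R,6S,9R,10S), C11 equatorial and syn to C20 | OC[C@@H]1C(C)=C[C@H](O[Si](C)(C)C(C)(C)C)[C@@H]2C(C)(C)CCC[C@@]12C | intermediate
14 | C11 1-phenyl-1H-tetrazol-5-yl sulfide (5R,6S,9R,10R) | C(Sc1nnnn1-c1ccccc1)[C@@H]2C(C)=C[C@H](O[Si](C)(C)C(C)(C)C)[C@@H]3C(C)(C)CCC[C@@]23C | intermediate
15 | C11 1-phenyl-1H-tetrazol-5-yl sulfone (5R,6S,9R,10R) | C(S(=O)(=O)c1nnnn1-c1ccccc1)[C@@H]2C(C)=C[C@H](O[Si](C)(C)C(C)(C)C)[C@@H]3C(C)(C)CCC[C@@]23C | intermediate
16 | 17-hydroxy sulfone (5R,6S,9S,10R) | C(S(=O)(=O)c1nnnn1-c1ccccc1)[C@@H]2C(CO)=C[C@H](O[Si](C)(C)C(C)(C)C)[C@@H]3C(C)(C)CCC[C@@]23C | intermediate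
17 | 6,17-bis-O-TBS sulfone (5R,6S,9S,10R) | C(S(=O)(=O)c1nnnn1-c1ccccc1)[C@@H]2C(CO[Si](C)(C)C(C)(C)C)=C[C@H](O[Si](C)(C)C(C)(C)C)[C@@H]3C(C)(C)CCC[C@@]23C | intermediate
18 | (R)-2-methylglycidol, (R)-(2-methyloxiran-2-yl)methanol | C[C@]1(CO1)CO | starting material
19 | (S)-triethyl[(2-methyloxiran-2-yl)methoxy]silane | C[C@]1(CO1)CO[Si](CC)(CC)CC | intermediate
20 | (S)-2-methyl-1-(triethylsilyloxy)but-3-en-2-ol | C=C[C@](C)(O)CO[Si](CC)(CC)CC | intermediate
21 | (S)-2-methylbut-3-ene-1,2-diol bis(triethylsilyl) ether | C=C[C@](C)(O[Si](CC)(CC)CC)CO[Si](CC)(CC)CC | intermediate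
22 | (S)-2-methyl-2-(triethylsilyloxy)but-3-enal | C=C[C@](C)(O[Si](CC)(CC)CC)C=O | intermediate
23 | (5R,6S,9S,10S,13S,11E)-6,17-bis(TBS-oxy)-13-(triethylsilyloxy)labda-7,11,14-triene | C=C[C@](C)(O[Si](CC)(CC)CC)/C=C/[C@@H]1C(CO[Si](C)(C)C(C)(C)C)=C[C@H](O[Si](C)(C)C(C)(C)C)[C@@H]2C(C)(C)CCC[C@@]12C | intermediate
24 | (5R,6S,9S,10S,13S,11E)-labda-7,11,14-triene-6,13,17-triol | C=C[C@](C)(O)/C=C/[C@@H]1C(CO)=C[C@H](O)[C@@H]2C(C)(C)CCC[C@@]12C | intermediate
25 | (5R,6S,9S,10S,13S,11E)-6,17-diacetoxylabda-7,11,14-trien-13-ol (CNP0103498.1) | C=C[C@](C)(O)/C=C/[C@@H]1C(COC(C)=O)=C[C@H](OC(C)=O)[C@@H]2C(C)(C)CCC[C@@]12C | target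

**Totals**
Total steps: 20. Longest linear sequence: 16 (steps 1–13 and 18–20). The aldehyde 22 takes four steps (14–17).

**Steps most likely to fail**
(a) The cycloaddition, step 1. The cis methyl of the diene may make the cycloaddition so slow that acid-induced oligomerisation of the diene competes. The higher temperature it needs may also erode facial selectivity. The fallback sets out from 1 and returns at 3, forming the same two bonds with an activated diene whose extra oxygen is excised afterwards. Mesityl oxide is converted with LiN(i-Pr)2 and i-Pr3SiOTf into 4-methyl-2-(triisopropylsilyloxy)penta-1,3-diene F1, a 2-silyloxydiene of the class this catalyst handles best and far more nucleophilic at its CH2 terminus. The same catalyst should join it to 1 at −78 °C to give the C2 silyl enol ether adduct F2. CsF with PhNTf2 turns this directly into the C2 enol triflate F3, and Pd(OAc)2, PPh3, HCO2H and n-Bu3N in DMF replace the triflate by hydrogen to give 3.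

(b) The allylic oxidation, step 12. Hydrogen abstraction at C9 or C6 may compete with abstraction at C17, and the alcohol may be over-oxidised to the enal. The fallback sets out from 15 and returns at 16, replacing C–H oxidation by epoxide isomerisation and oxygen transposition. mCPBA (NaHCO3, CH2Cl2, 0 °C) should epoxidise C7=C8 on the face anti to C20 and the silyloxy group to give the 7,8-epoxide F4. Cp2TiCl (from Cp2TiCl2 and Mn dust, THF) opens it at the tertiary C8 and terminates by loss of a C17 hydrogen to give the exo-methylene 8(17)-en-7-ol F5. Ph3SiOReO3 (2 mol%, Et2O, −50 → 0 °C) then shifts the oxygen 1,3 to the primary position, with the alkene returning to the more substituted C7=C8, which is 16.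

(c) The olefination, step 18. Addition of the hindered sulfonyl anion to the α-quaternary aldehyde may be slow, leaving time for β-elimination of sulfinate across C9–C11 or for self-condensation, and geometric selectivity may be poor. The fallback sets out from 17 and 18 and returns at 24, using a much smaller electrophile and building the carbinol and vinyl group afterwards. Compound 18 is oxidised (SO3·pyridine, DMSO, Et3N) to (S)-2-methyloxirane-2-carbaldehyde F6. The same olefination with 17 should give the (11E)-vinyl epoxide F7. Me3S+ I− and n-BuLi (THF, −10 °C → rt) open the epoxide at its CH2 terminus and expel Me2S to give the 13-hydroxy-6,17-bis-O-TBS triene F8, and n-Bu4NF gives 24.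

**Further compounds**
F1 | step 1 | 4-methyl-2-(triisopropylsilyloxy)penta-1,3-diene | C=C(O[Si](C(C)C)(C(C)C)C(C)C)C=C(C)C
F2 | step 1 | cis-fused ene-dione adduct with a C2 triisopropylsilyl enol ether (C2=C3) | O=C1C(C)=CC(=O)[C@H]2C(C)(C)C=C(O[Si](C(C)C)(C(C)C)C(C)C)C[C@@]12C
F3 | step 1 | cis-fused ene-dione with a C2 enol triflate (C2=C3) | O=C1C(C)=CC(=O)[C@H]2C(C)(C)C=C(OS(=O)(=O)C(F)(F)F)C[C@@]12C
F4 | step 12 | 7,8-epoxide of 15, oxygen anti to C20 | C(S(=O)(=O)c1nnnn1-c1ccccc1)[C@@H]2[C@@]3(C)O[C@H]3[C@H](O[Si](C)(C)C(C)(C)C)[C@@H]4C(C)(C)CCC[C@@]24C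
F5 | step 12 | 8(17)-en-7-ol sulfone, 7-OH anti to C20 | C(S(=O)(=O)c1nnnn1-c1ccccc1)[C@@H]2C(=C)[C@@H](O)[C@H](O[Si](C)(C)C(C)(C)C)[C@@H]3C(C)(C)CCC[C@@]23C
F6 | step 18 | (S)-2-methyloxirane-2-carbaldehyde | C[C@]1(CO1)C=O
F7 | step 18 | (11E)-vinyl epoxide, 6,17-bis-O-TBS, C13/C14 oxirane | C[C@]1(CO1)/C=C/[C@@H]2C(CO[Si](C)(C)C(C)(C)C)=C[C@H](O[Si](C)(C)C(C)(C)C)[C@@H]3C(C)(C)CCC[C@@]23C
F8 | step 18 | (13S,11E)-6,17-bis(TBS-oxy)labda-7,11,14-trien-13-ol | C=C[C@](C)(O)/C=C/[C@@H]1C(CO[Si](C)(C)C(C)(C)C)=C[C@H](O[Si](C)(C)C(C)(C)C)[C@@H]2C(C)(C)CCC[C@@]12C
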